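## Structural features

The target is a trans-2,3-disubstituted 2,3-dihydrobenzofuran. Ring A is the fused benzene ring, C2 carries the 4-hydroxyphenyl ring B, C3 carries a 2,4-dihydroxybenzoyl group (ring D), and C5 carries a CH2CH2C(=O) chain that ends in a second 2,4-dihydroxyphenyl ring (ring E). The stereocentres C2 and C3 are adjacent and both S, with the C2 aryl and the C3 aroyl group on opposite faces. Formally the molecule is a chalcone and a dihydrochalcone of the same oxygenation pattern, joined through C3–C3a and O1–C2, so both halves can come from one acetophenone. C3 is benzylic and alpha to a ketone, so it epimerises easily and rests trans. C2 is more delicate: O1–C2 is a benzylic aryl ether para to the ring B hydroxyl, so acid or base can expel the ring A phenoxide through a para-quinone methide and racemise C2, and the same bond can be hydrogenolysed. The real difficulty is therefore the absolute configuration at C2, which has no robust neighbouring centre to lean on, in a molecule with five phenols of which the ortho hydroxyl of ring D is a competing nucleophile. The key step uses exactly this feature: because C2 is para to the ring B hydroxyl, O1–C2 can be formed by adding the ring A phenol to the methide carbon of a para-quinone methide, the polarity that oxidative chalcone dimerisation uses.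

## Logic of the disconnections

**18 to 17.** The four O–CH2Ph bonds on rings D and E are cut. The ortho oxygen of ring D must be capped while the furan ring forms, and benzyl can be removed without acid or base. The skeleton is unchanged. The forward step must be neutral and must leave O1–C2 and the two ketones alone.

**17 to 15 (through 16).** O1–C2 is cut. This removes the ring and both stereocentres at once and leads to an achiral, acyclic isomer. The forward step must generate 16 from 15 under a chiral acid, close the ring on one face of the methide carbon, and let C3 relax to trans. 15 must reach this step with both phenols free and without earlier racemic closure.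

**15 to 14.** Two O–Si bonds are put back, on the ring A and ring B oxygens. With both phenols masked, neither a nucleophile nor a quinone methide is available during the basic coupling that precedes. Unmasking must be close to neutral, which rules out acid-labile acetals and base-labile esters.

**14 to 8 and 13.** The bond from the alpha carbon to ring A (later C3–C3a) is cut. This divides the molecule into two fifteen-carbon halves of similar size, both derived from 3. The forward step is an sp2–sp2 coupling that forms a trisubstituted alkene next to an ortho substituent. Alkene geometry is not critical, because it is erased in 16.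

**13 back to 10.** C–B is traced to C–Br (12), the saturated chain to the enone (11), and the silyl ether to the phenol (10). The forward reduction must be a 1,4-reduction that spares aryl bromide and benzyl ethers.

**10 to 3 and 9; 8 to 6, 5, then 3 and 4.** Each enone C=C is cut to a methyl ketone and an aldehyde. Taking the bromine from 9 avoids brominating a phenol beside the activated ring E. The alpha bromine of 8 is traced to addition–elimination on 6, which requires the alkene to react faster than ring D.

**3 to 1 and 2.** Two O–benzyl bonds are cut, leaving commercial materials.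

## Other disconnections considered

Alternative 1: The cut removes ring A itself (C3a–C7a, C4–C5, C6–C7). In the forward step the ynol-ether diyne A2, tethered through O1, C2 and C3, and the alkyne A3 cyclotrimerise on Cp*RuCl(cod) to give the silylated dihydrobenzofuran A1.
- In favour: both stereocentres are set earlier in an open chain, where asymmetric aldol or propargylation chemistry is strong. The silyl group steers the alkyne to the meta position. Ring B is a benzyl ether, so C2 cannot reopen through a quinone methide.
- Against: A1 is far from the target. The silyl group must be removed, two PMB ethers cleaved, two primary alcohols oxidised, the same aryl nucleophile added twice and the carbinols oxidised again, all next to an epimerisable C3 with a beta aryloxy leaving group, before global debenzylation. Ynol ethers of secondary benzylic alcohols are also hard to prepare and acid-sensitive.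
- Comparison: on configurational security of C2 this alternative is the better one. On precedent for the ring-forming event (diyne–alkyne cyclotrimerisation is an established reaction type) it is at least equal. On structure and step economy it is clearly worse: about six steps follow its key step, and neither resorcinol ketone is in place, whereas the chosen plan needs one step after the key step and brings both ketones from 3.

Alternative 2: The cut is O1–C7a. In the forward step the bromo hydroxy diester A5 undergoes palladium-catalysed intramolecular etherification (Pd(OAc)2, di-tert-butylbiarylphosphine, Cs2CO3) to the diester A4, with the base equilibrating C3 to trans.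
- In favour: the carbinol centre can be set by well-precedented asymmetric reduction or aldol chemistry. Five-membered aryl ether closure is a known reaction. C2 is again protected from quinone methide opening.
- Against: A5 is a beta-hydroxy ester with a doubly activated alpha hydrogen. Under Cs2CO3 and heat, retro-aldol cleavage (which would erase the carbinol configuration), E1cB dehydration and beta-hydride elimination from the palladium alkoxide all compete. After the closure two esters must become two aryl ketones by organometallic addition, again beside an epimerisable C3 with a beta leaving group.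
- Comparison: the source of absolute configuration is better precedented than in the chosen plan, and C2 is more robust; these points go to the alternative. The closure itself is about equal in reliability. The chosen plan is better in convergence (the alternative installs both ketones late, three to four steps after its key step) and avoids strong base on a labile aldol.

Alternative 3: The cut is C2–C3. In the forward step the diazoketone A7 loses N2 on Rh2(PTTL)4, dirhodium tetrakis(N-phthaloyl-tert-leucinate), whose handedness is selected to furnish (2S,3S)-A6; the carbene inserts into the OCH2Ar C–H bond, and DBU then equilibrates C3 to give the bromide A6.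
- In favour: ring D and its ketone are already in place. The inserting C–H bond is activated by oxygen and by an electron-rich aryl group. Aryl diazoacetates in the same ring-forming mode are a close, highly enantioselective precedent. C2 is configurationally fixed because ring B is a benzyl ether.
- Against: the acceptor is a ketone, not an ester, so Wolff rearrangement and weaker enantiocontrol are real concerns. The ortho benzyloxy CH2 of ring D is an equally activated insertion site, leading to a six-membered ring. The C5 bromide must still be converted into the 3-aryl-3-oxopropyl chain (two to three steps in the presence of the epimerisable C3) before five benzyl ethers are removed. A diazo compound must also be handled.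
- Comparison: the stereo-defining step has closer precedent than the chosen one and gives a more robust C2; on these two points the alternative is better. Both plans rely equally on thermodynamic trans control at C3. The chosen plan is better on step economy after the key step (one step against three to four), on convergence, and in having no competing reactive site of the same kind in the substrate.

Key step: step 11

Remark: the structures of 15 and 17 follow from the target atom by atom. 15 is an isomer of 17, its alkene is E (aroyl outranks aryl at the alpha carbon), and 17 and 18 are (2S,3S) with C2 aryl and C3 aroyl trans.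

Remark: the enantiomer of the acid is chosen so that (2S,3S)-17 is formed. The sense of induction cannot be derived with certainty.

Remark: 8 is written as the Z isomer. Any E isomer carried along is of no consequence, because the geometry is lost in 16.

## Route

Step 1
Reactants: 1 2,4-dihydroxyacetophenone; 2 benzyl bromide
Product: 3 1-[2,4-bis(benzyloxy)phenyl]ethan-1-one
Conditions: BnBr (2.3 equiv), K2CO3 (3 equiv), KI (cat.), DMF, 70 °C
Reagents that add atoms: benzyl bromide (second equivalent of 2), BrCc1ccccc1
Why: Williamson etherification of both phenols, one equivalent of 2 for each; the chelated ortho hydroxyl reacts last and needs DMF, iodide catalysis and heat. Ring D then carries the ortho benzyl ether that later blocks six-membered closure.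

Step 2
Reactants: 3 1-[2,4-bis(benzyloxy)phenyl]ethan-1-one; 4 4-hydroxybenzaldehyde
Product: 5 (E)-1-[2,4-bis(benzyloxy)phenyl]-3-(4-hydroxyphenyl)prop-2-en-1-one
Conditions: KOH (50% aq, excess), EtOH, rt, 48 h; then cold dilute HCl to pH 5
Reagents that add atoms: none
Why: Claisen–Schmidt condensation; the aldehyde reacts as its phenoxide, which is slow but workable in concentrated KOH, and dehydration gives the conjugated E alkene. With the ortho oxygen benzylated no flavanone can form.

Step 3
Reactants: 5 (E)-1-[2,4-bis(benzyloxy)phenyl]-3-(4-hydroxyphenyl)prop-2-en-1-one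
Product: 6 (E)-1-[2,4-bis(benzyloxy)phenyl]-3-[4-(triisopropylsilyloxy)phenyl]prop-2-en-1-one
Conditions: TIPSCl (1.3 equiv), imidazole (2.5 equiv), DMF, rt
Reagents that add atoms: triisopropylsilyl chloride, CC(C)[Si](Cl)(C(C)C)C(C)C
Why: Standard imidazole-mediated silylation of the only free phenol. The bulky triisopropylsilyl group is chosen because this aryl silyl ether is conjugated through ring B to the enone carbonyl (a vinylogous silyl ester), so it is more labile than usual and must survive the amine of step 4 and the aqueous base of step 9.

Step 4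
Reactants: 6 (E)-1-[2,4-bis(benzyloxy)phenyl]-3-[4-(triisopropylsilyloxy)phenyl]prop-2-en-1-one
Product: 8 (Z)-2-bromo-1-[2,4-bis(benzyloxy)phenyl]-3-[4-(triisopropylsilyloxy)phenyl]prop-2-en-1-one, via anti-dibromide 7 (not isolated)
Conditions: Br2 (1.05 equiv), CH2Cl2, −40 °C; then Et3N (3 equiv), −40 °C to rt
Reagents that add atoms: bromine, BrBr
Why: Bromine addition to the electron-rich styrenyl C=C should outrun substitution on ring D at low temperature with one equivalent of Br2. Et3N then removes the acidic alpha hydrogen and the benzylic beta bromide leaves (E1cB-type dehydrobromination), giving mainly the more stable Z alkene with ring B trans to the aroyl group.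

Step 5
Reactants: 3 1-[2,4-bis(benzyloxy)phenyl]ethan-1-one; 9 3-bromo-4-hydroxybenzaldehyde
Product: 10 (E)-1-[2,4-bis(benzyloxy)phenyl]-3-(3-bromo-4-hydroxyphenyl)prop-2-en-1-one
Conditions: KOH (50% aq, excess), EtOH, rt, 48 h; then cold dilute HCl to pH 5
Reagents that add atoms: none
Why: Claisen–Schmidt condensation as in step 2. The bromine that marks the later C3a position comes with the aldehyde, so no phenol bromination beside the activated ring E is needed.

Step 6
Reactants: 10 (E)-1-[2,4-bis(benzyloxy)phenyl]-3-(3-bromo-4-hydroxyphenyl)prop-2-en-1-one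
Product: 11 (E)-1-[2,4-bis(benzyloxy)phenyl]-3-[3-bromo-4-(tert-butyldimethylsilyloxy)phenyl]prop-2-en-1-one
Conditions: TBSCl (1.3 equiv), imidazole (2.5 equiv), DMF, rt
Reagents that add atoms: tert-butyldimethylsilyl chloride, CC(C)(C)[Si](C)(C)Cl
Why: Standard silylation. The smaller tert-butyldimethylsilyl group is used because this oxygen is ortho to the carbon that is borylated and coupled.

Step 7
Reactants: 11 (E)-1-[2,4-bis(benzyloxy)phenyl]-3-[3-bromo-4-(tert-butyldimethylsilyloxy)phenyl]prop-2-en-1-one
Product: 12 1-[2,4-bis(benzyloxy)phenyl]-3-[3-bromo-4-(tert-butyldimethylsilyloxy)phenyl]propan-1-one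
Conditions: Cu(OAc)2·H2O (5 mol%), 1,2-bis(diphenylphosphino)benzene (5 mol%), (EtO)2MeSiH (2 equiv), t-BuOH (2 equiv), toluene, rt
Reagents that add atoms: none
Why: Copper hydride conjugate reduction: hydride adds to the beta carbon, tert-butanol protonates the copper enolate and the silane regenerates Cu–H. Aryl bromide, benzyl ethers, silyl ether and ketone are left alone, which H2 over Pd/C could not guarantee.

Step 8
Reactants: 12 1-[2,4-bis(benzyloxy)phenyl]-3-[3-bromo-4-(tert-butyldimethylsilyloxy)phenyl]propan-1-one
Product: 13 1-[2,4-bis(benzyloxy)phenyl]-3-[4-(tert-butyldimethylsilyloxy)-3-(4,4,5,5-tetramethyl-1,3,2-dioxaborolan-2-yl)phenyl]propan-1-one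
Conditions: B2pin2 (1.3 equiv), PdCl2(dppf) (5 mol%), KOAc (3 equiv), 1,4-dioxane, 85 °C
Reagents that add atoms: bis(pinacolato)diboron, CC1(C)OB(OC1(C)C)B1OC(C)(C)C(C)(C)O1
Why: Miyaura borylation: oxidative addition of the aryl bromide to zerovalent palladium, acetate-assisted transmetallation with B2pin2 and reductive elimination. KOAc is too weak to enolise the ketone or cleave the silyl ether.

Step 9
Reactants: 8 (Z)-2-bromo-1-[2,4-bis(benzyloxy)phenyl]-3-[4-(triisopropylsilyloxy)phenyl]prop-2-en-1-one; 13 1-[2,4-bis(benzyloxy)phenyl]-3-[4-(tert-butyldimethylsilyloxy)-3-(4,4,5,5-tetramethyl-1,3,2-dioxaborolan-2-yl)phenyl]propan-1-one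
Product: 14 (E)-1-[2,4-bis(benzyloxy)phenyl]-2-[5-[3-[2,4-bis(benzyloxy)phenyl]-3-oxopropyl]-2-(tert-butyldimethylsilyloxy)phenyl]-3-[4-(triisopropylsilyloxy)phenyl]prop-2-en-1-one
Conditions: Pd(OAc)2 (5 mol%), SPhos (10 mol%), K3PO4 (3 equiv), toluene/H2O 10:1, 50 °C
Reagents that add atoms: none
Why: Suzuki–Miyaura coupling; alpha-bromo enones add readily to zerovalent palladium with retention of geometry, and SPhos lets the ortho-substituted boronate transmetallate at 50 °C. Both phenols are masked, so neither a phenoxide nucleophile nor a quinone methide is available for closure in the basic medium.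

Step 10
Reactants: 14 (E)-1-[2,4-bis(benzyloxy)phenyl]-2-[5-[3-[2,4-bis(benzyloxy)phenyl]-3-oxopropyl]-2-(tert-butyldimethylsilyloxy)phenyl]-3-[4-(triisopropylsilyloxy)phenyl]prop-2-en-1-one
Product: 15 (E)-1-[2,4-bis(benzyloxy)phenyl]-2-[5-[3-[2,4-bis(benzyloxy)phenyl]-3-oxopropyl]-2-hydroxyphenyl]-3-(4-hydroxyphenyl)prop-2-en-1-one
Conditions: HF·pyridine (excess), pyridine, THF, 0 °C to rt; pH 7 phosphate buffer work-up
Reagents that add atoms: none
Why: Fluoride cleaves both aryl silyl ethers, driven by the Si–F bond. The pyridine-buffered reagent is neither basic enough to form the ring B phenoxide nor acidic enough to tautomerise the enone, so 15 should be isolated without racemic closure.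

Step 11
Reactants: 15 (E)-1-[2,4-bis(benzyloxy)phenyl]-2-[5-[3-[2,4-bis(benzyloxy)phenyl]-3-oxopropyl]-2-hydroxyphenyl]-3-(4-hydroxyphenyl)prop-2-en-1-one
Product: 17 [(2S,3S)-5-[3-[2,4-bis(benzyloxy)phenyl]-3-oxopropyl]-2-(4-hydroxyphenyl)-2,3-dihydro-1-benzofuran-3-yl][2,4-bis(benzyloxy)phenyl]methanone, via para-quinone methide 16 (not isolated)
Conditions: 3,3'-bis(2,4,6-triisopropylphenyl)-1,1'-binaphthyl-2,2'-diyl hydrogen phosphate (10 mol%, the enantiomer that furnishes (2S,3S)-17), toluene, −20 °C; filtration through silica at full conversion
Reagents that add atoms: none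
Why: Proposed new method: the phosphoric acid is expected to relay the ring B hydroxyl proton through its P(=O)OH unit onto the enone (oxygen first, then the alpha carbon), converting the 4-hydroxystyryl ketone 15 into the para-quinone methide 16 and erasing the alkene geometry; the closest known reaction type is the chiral phosphoric acid-catalysed 1,6-addition of phenols and other heteroatom nucleophiles to para-quinone methides, including methides formed in situ from 4-hydroxystyrenes, together with the racemic closure of 2-hydroxyaryl quinone methides to 2-aryl-2,3-dihydrobenzofurans. The ring A hydroxyl then adds to the methide carbon and ring B re-aromatises, which forms O1–C2 and closes the dihydrofuran ring in a 5-exo-trig mode with respect to the exocyclic methide double bond, whereas direct oxa-Michael addition to the enone of 15 would be a disfavoured 5-endo-trig process, so closure should run only through the catalyst-bound tautomer. C2 is set by the catalyst: the phosphate holds the quinone carbonyl through P–OH and the attacking phenol through P=O, and the 2,4,6-triisopropylphenyl walls are expected to leave one face of the methide open. C3 is not set kinetically; it is benzylic and alpha to the ketone, equilibrates through the enol under the same acid, and should settle trans to the C2 aryl group, which gives (2S,3S) once C2 is S. The step needs face selectivity at C2 (catalyst), trans selectivity (thermodynamic) and chemoselectivity for the five-membered closure: the benzyl ether on the ortho oxygen of ring D removes the only other phenol that could reach the methide carbon in a six-membered flavanone-type closure, and the two alkoxy donors of ring D make the aroyl carbon a poor electrophile for attack by the ring A phenol followed by dehydration to a benzofuran. Background closure is held back by the absence of base, the non-polar solvent and the low temperature, and reversal by retro-1,6-elimination, which would racemise C2, is limited by removing the acid as soon as 15 is consumed.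

Step 12
Reactants: 17 [(2S,3S)-5-[3-[2,4-bis(benzyloxy)phenyl]-3-oxopropyl]-2-(4-hydroxyphenyl)-2,3-dihydro-1-benzofuran-3-yl][2,4-bis(benzyloxy)phenyl]methanone
Product: 18 (2S,3S)-3-(2,4-dihydroxybenzoyl)-5-[3-(2,4-dihydroxyphenyl)-3-oxopropyl]-2-(4-hydroxyphenyl)-2,3-dihydro-1-benzofuran (CNP0136359.1)
Conditions: H2 (1 atm), Pd/C (10%), EtOAc, rt; stopped at the uptake of four equivalents
Reagents that add atoms: none
Why: Hydrogenolysis of four primary aryl benzyl ethers on palladium under neutral conditions. The secondary, ring-bound and hindered O1–C2 ether and the chelated aryl ketones should react much more slowly, and the neutral medium keeps C2 (no quinone methide opening) and C3 intact.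

## Compound list

1 | 2,4-dihydroxyacetophenone | CC(=O)c1ccc(O)cc1O | starting material
2 | benzyl bromide | BrCc1ccccc1 | starting material
3 | 1-[2,4-bis(benzyloxy)phenyl]ethan-1-one | CC(=O)c1ccc(OCc2ccccc2)cc1OCc1ccccc1 | intermediate
4 | 4-hydroxybenzaldehyde | O=Cc1ccc(O)cc1 | starting material
5 | (E)-1-[2,4-bis(benzyloxy)phenyl]-3-(4-hydroxyphenyl)prop-2-en-1-one | O=C(/C=C/c1ccc(O)cc1)c1ccc(OCc2ccccc2)cc1OCc1ccccc1 | intermediate
6 | (E)-1-[2,4-bis(benzyloxy)phenyl]-3-[4-(triisopropylsilyloxy)phenyl]prop-2-en-1-one | O=C(/C=C/c1ccc(O[Si](C(C)C)(C(C)C)C(C)C)cc1)c1ccc(OCc2ccccc2)cc1OCc1ccccc1 | intermediate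
7 | (2R*,3S*)-2,3-dibromo-1-[2,4-bis(benzyloxy)phenyl]-3-[4-(triisopropylsilyloxy)phenyl]propan-1-one (racemic anti-addition product, one enantiomer drawn) | O=C([C@H](Br)[C@H](Br)c1ccc(O[Si](C(C)C)(C(C)C)C(C)C)cc1)c1ccc(OCc2ccccc2)cc1OCc1ccccc1 | intermediate (not isolated)
8 | (Z)-2-bromo-1-[2,4-bis(benzyloxy)phenyl]-3-[4-(triisopropylsilyloxy)phenyl]prop-2-en-1-one | O=C(/C(Br)=C/c1ccc(O[Si](C(C)C)(C(C)C)C(C)C)cc1)c1ccc(OCc2ccccc2)cc1OCc1ccccc1 | intermediate
9 | 3-bromo-4-hydroxybenzaldehyde | O=Cc1ccc(O)c(Br)c1 | starting material
10 | (E)-1-[2,4-bis(benzyloxy)phenyl]-3-(3-bromo-4-hydroxyphenyl)prop-2-en-1-one | O=C(/C=C/c1ccc(O)c(Br)c1)c1ccc(OCc2ccccc2)cc1OCc1ccccc1 | intermediate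
11 | (E)-1-[2,4-bis(benzyloxy)phenyl]-3-[3-bromo-4-(tert-butyldimethylsilyloxy)phenyl]prop-2-en-1-one | O=C(/C=C/c1ccc(O[Si](C)(C)C(C)(C)C)c(Br)c1)c1ccc(OCc2ccccc2)cc1OCc1ccccc1 | intermediate
12 | 1-[2,4-bis(benzyloxy)phenyl]-3-[3-bromo-4-(tert-butyldimethylsilyloxy)phenyl]propan-1-one | O=C(CCc1ccc(O[Si](C)(C)C(C)(C)C)c(Br)c1)c1ccc(OCc2ccccc2)cc1OCc1ccccc1 | intermediate
13 | 1-[2,4-bis(benzyloxy)phenyl]-3-[4-(tert-butyldimethylsilyloxy)-3-(4,4,5,5-tetramethyl-1,3,2-dioxaborolan-2-yl)phenyl]propan-1-one | O=C(CCc1ccc(O[Si](C)(C)C(C)(C)C)c(B2OC(C)(C)C(C)(C)O2)c1)c1ccc(OCc2ccccc2)cc1OCc1ccccc1 | intermediate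
14 | (E)-1-[2,4-bis(benzyloxy)phenyl]-2-[5-[3-[2,4-bis(benzyloxy)phenyl]-3-oxopropyl]-2-(tert-butyldimethylsilyloxy)phenyl]-3-[4-(triisopropylsilyloxy)phenyl]prop-2-en-1-one | O=C(c1ccc(OCc2ccccc2)cc1OCc1ccccc1)/C(c1cc(CCC(=O)c2ccc(OCc3ccccc3)cc2OCc2ccccc2)ccc1O[Si](C)(C)C(C)(C)C)=C/c1ccc(O[Si](C(C)C)(C(C)C)C(C)C)cc1 | intermediate
15 | (E)-1-[2,4-bis(benzyloxy)phenyl]-2-[5-[3-[2,4-bis(benzyloxy)phenyl]-3-oxopropyl]-2-hydroxyphenyl]-3-(4-hydroxyphenyl)prop-2-en-1-one | O=C(c1ccc(OCc2ccccc2)cc1OCc1ccccc1)/C(c1cc(CCC(=O)c2ccc(OCc3ccccc3)cc2OCc2ccccc2)ccc1O)=C/c1ccc(O)cc1 | intermediate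
16 | 1-[2,4-bis(benzyloxy)phenyl]-2-[5-[3-[2,4-bis(benzyloxy)phenyl]-3-oxopropyl]-2-hydroxyphenyl]-3-(4-oxocyclohexa-2,5-dien-1-ylidene)propan-1-one (alpha carbon configurationally labile, no defined stereochemistry) | O=C(c1ccc(OCc2ccccc2)cc1OCc1ccccc1)C(c1cc(CCC(=O)c2ccc(OCc3ccccc3)cc2OCc2ccccc2)ccc1O)C=C1C=CC(=O)C=C1 | intermediate (not isolated)
17 | [(2S,3S)-5-[3-[2,4-bis(benzyloxy)phenyl]-3-oxopropyl]-2-(4-hydroxyphenyl)-2,3-dihydro-1-benzofuran-3-yl][2,4-bis(benzyloxy)phenyl]methanone | O=C(CCc1ccc2c(c1)[C@H](C(=O)c1ccc(OCc3ccccc3)cc1OCc1ccccc1)[C@@H](c1ccc(O)cc1)O2)c1ccc(OCc2ccccc2)cc1OCc1ccccc1 | intermediate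
18 | (2S,3S)-3-(2,4-dihydroxybenzoyl)-5-[3-(2,4-dihydroxyphenyl)-3-oxopropyl]-2-(4-hydroxyphenyl)-2,3-dihydro-1-benzofuran | O=C(CCc1ccc2c(c1)[C@H](C(=O)c1ccc(O)cc1O)[C@@H](c1ccc(O)cc1)O2)c1ccc(O)cc1O | target

## Step count and least certain steps

Total: 12 steps. Longest linear sequence: 9 steps (1, 5, 6, 7, 8, 9, 10, 11, 12). Compound 3 is also sold; buying it would remove step 1.

**Step 11 (key step, the only step beyond known chemistry).**
- What may go wrong: insufficient discrimination between the two faces of the methide carbon. Erosion by uncatalysed closure, or by reversible opening and reclosure of the product. Diversion by attack of the ring A phenol on the aroyl carbon and dehydration.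
- Fallback, known chemistry: from 15, catalytic K2CO3 in THF/MeOH at rt effects the established non-selective base-mediated tautomerisation and oxa-1,6-addition, giving the racemic trans tetrabenzyl ether F1. Preparative HPLC on a cellulose tris(3,5-dimethylphenylcarbamate) phase separates 17 from its (2R,3R) enantiomer F2. F2 is returned to F1 with the same base, which racemises C2 through the quinone methide, and is resolved again. The route is rejoined at 17.

**Step 4.**
- What may go wrong: electrophilic substitution on the activated ring D (para to the ortho benzyloxy group) competing with addition to the alkene, or over-bromination.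
- Fallback without bromine on an aryl-rich alkene: from 3, CuBr2 in EtOAc/CHCl3 at reflux brominates the methyl group to give 2-bromo-1-[2,4-bis(benzyloxy)phenyl]ethan-1-one F3. PPh3 in toluene gives the phosphonium bromide F4, and aqueous Na2CO3 the stabilised ylide F5. N-Bromosuccinimide in CH2Cl2 brominates the ylide carbon, by far the most nucleophilic site, to give the bromo ylide F6. A Wittig reaction of F6 with 4-(triisopropylsilyloxy)benzaldehyde F7 (from 4, triisopropylsilyl chloride, imidazole) in toluene at 90 °C rejoins the route at 8.

**Step 9.**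
- What may go wrong: slow transmetallation of the ortho-substituted boronate with protodeboronation, or loss of silyl groups in the aqueous base followed by base-triggered racemic closure.
- Fallback, base-free: from 12, Pd(PPh3)4 and hexamethylditin in toluene at 100 °C give the arylstannane 1-[2,4-bis(benzyloxy)phenyl]-3-[4-(tert-butyldimethylsilyloxy)-3-(trimethylstannyl)phenyl]propan-1-one F8. Stille coupling of F8 with 8 (Pd(PPh3)4, CuI, DMF, 60 °C) rejoins the route at 14.

**Step 12.**
- What may go wrong: over-reduction, that is hydrogenolysis of the benzylic O1–C2 bond with ring opening, or reduction of an aryl ketone.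
- Fallback, non-reductive: from 17, BCl3 with pentamethylbenzene as benzyl cation scavenger in CH2Cl2 at −78 °C, quenched cold with buffered methanol, gives 18 directly. The ring B phenol is converted in the flask to an aryloxyborane, which together with the acyl group at C3 disfavours ionisation of O1–C2. Nothing in this medium can reduce the ether or the ketones. No new compound arises (F0).

## Further compounds

F1 | step 11 | racemic trans-[5-[3-[2,4-bis(benzyloxy)phenyl]-3-oxopropyl]-2-(4-hydroxyphenyl)-2,3-dihydro-1-benzofuran-3-yl][2,4-bis(benzyloxy)phenyl]methanone (1:1 mixture of 17 and F2) | O=C(CCc1ccc2c(c1)[C@H](C(=O)c1ccc(OCc3ccccc3)cc1OCc1ccccc1)[C@@H](c1ccc(O)cc1)O2)c1ccc(OCc2ccccc2)cc1OCc1ccccc1.O=C(CCc1ccc2c(c1)[C@@H](C(=O)c1ccc(OCc3ccccc3)cc1OCc1ccccc1)[C@H](c1ccc(O)cc1)O2)c1ccc(OCc2ccccc2)cc1OCc1ccccc1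
F2 | step 11 | [(2R,3R)-5-[3-[2,4-bis(benzyloxy)phenyl]-3-oxopropyl]-2-(4-hydroxyphenyl)-2,3-dihydro-1-benzofuran-3-yl][2,4-bis(benzyloxy)phenyl]methanone | O=C(CCc1ccc2c(c1)[C@@H](C(=O)c1ccc(OCc3ccccc3)cc1OCc1ccccc1)[C@H](c1ccc(O)cc1)O2)c1ccc(OCc2ccccc2)cc1OCc1ccccc1
F3 | step 4 | 2-bromo-1-[2,4-bis(benzyloxy)phenyl]ethan-1-one | O=C(CBr)c1ccc(OCc2ccccc2)cc1OCc1ccccc1
F4 | step 4 | [2-[2,4-bis(benzyloxy)phenyl]-2-oxoethyl]triphenylphosphonium bromide | O=C(C[P+](c1ccccc1)(c1ccccc1)c1ccccc1)c1ccc(OCc2ccccc2)cc1OCc1ccccc1.[Br-]
F5 | step 4 | 1-[2,4-bis(benzyloxy)phenyl]-2-(triphenylphosphoranylidene)ethan-1-one | O=C(C=P(c1ccccc1)(c1ccccc1)c1ccccc1)c1ccc(OCc2ccccc2)cc1OCc1ccccc1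
F6 | step 4 | 2-bromo-1-[2,4-bis(benzyloxy)phenyl]-2-(triphenylphosphoranylidene)ethan-1-one | O=C(C(Br)=P(c1ccccc1)(c1ccccc1)c1ccccc1)c1ccc(OCc2ccccc2)cc1OCc1ccccc1
F7 | step 4 | 4-(triisopropylsilyloxy)benzaldehyde | O=Cc1ccc(O[Si](C(C)C)(C(C)C)C(C)C)cc1
F8 | step 9 | 1-[2,4-bis(benzyloxy)phenyl]-3-[4-(tert-butyldimethylsilyloxy)-3-(trimethylstannyl)phenyl]propan-1-one | O=C(CCc1ccc(O[Si](C)(C)C(C)(C)C)c([Sn](C)(C)C)c1)c1ccc(OCc2ccccc2)cc1OCc1ccccc1
F0 | step 12 | none | none
A1 | alternative 1 | trans-2-(4-benzyloxyphenyl)-3-(4-methoxybenzyloxymethyl)-5-[3-(4-methoxybenzyloxy)propyl]-7-triethylsilyl-2,3-dihydrobenzofuran, (2S,3R) | COc1ccc(COCCCc2cc([Si](CC)(CC)CC)c3c(c2)[C@H](COCc2ccc(OC)cc2)[C@@H](c2ccc(OCc4ccccc4)cc2)O3)cc1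
A2 | alternative 1 | (1S,2R)-1-(4-benzyloxyphenyl)-2-[(4-methoxybenzyloxy)methyl]but-3-yn-1-yl 2-(triethylsilyl)ethynyl ether | CC[Si](CC)(CC)C#CO[C@H](c1ccc(OCc2ccccc2)cc1)[C@@H](COCc1ccc(OC)cc1)C#C
A3 | alternative 1 | 5-(4-methoxybenzyloxy)pent-1-yne | C#CCCCOCc1ccc(OC)cc1
A4 | alternative 2 | methyl (2S,3S)-2-(4-benzyloxyphenyl)-5-(3-methoxy-3-oxopropyl)-2,3-dihydrobenzofuran-3-carboxylate | COC(=O)CCc1ccc2c(c1)[C@H](C(=O)OC)[C@@H](c1ccc(OCc3ccccc3)cc1)O2
A5 | alternative 2 | methyl (3S)-3-(4-benzyloxyphenyl)-2-[2-bromo-5-(3-methoxy-3-oxopropyl)phenyl]-3-hydroxypropanoate (either C2 epimer) | COC(=O)CCc1ccc(Br)c(c1)C(C(=O)OC)[C@H](O)c1ccc(OCc2ccccc2)cc1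
A6 | alternative 3 | [(2S,3S)-5-bromo-2-(4-benzyloxyphenyl)-2,3-dihydrobenzofuran-3-yl][2,4-bis(benzyloxy)phenyl]methanone | Brc1ccc2c(c1)[C@H](C(=O)c1ccc(OCc3ccccc3)cc1OCc3ccccc3)[C@@H](c1ccc(OCc3ccccc3)cc1)O2
A7 | alternative 3 | 2-[2-(4-benzyloxybenzyloxy)-5-bromophenyl]-2-diazo-1-[2,4-bis(benzyloxy)phenyl]ethan-1-one | [N-]=[N+]=C(C(=O)c1ccc(OCc2ccccc2)cc1OCc1ccccc1)c1cc(Br)ccc1OCc1ccc(OCc2ccccc2)cc1
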